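The isoflavan is disconnected across its pyran ring at C3–C4 and O1–C2. C4 is an unsubstituted benzylic CH2 on the phloroglucinol-type ring A, ortho to the O1-bearing carbon C8a, so O1–C8a–C4a–C4 is a latent o-quinone methide and C2–C3, carrying ring B, is the carbonyl/α-carbon pair of an arylacetaldehyde. A chiral prolinol silyl ether turns that aldehyde into an enamine which traps the methide released from a freshly prepared ring-A salicyl alcohol; one operation thus forms both bonds, the pyran ring (as a lactol) and the only stereocentre, C3. Ring B travels as its 2,4,5-trimethoxy-3-prenylphenyl precursor and becomes the hydroxyquinone at the very end.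

Key step: step 8

Remark on the chemistry: prenyl = 3-methylbut-2-en-1-yl; at C3 the carbon C2 outranks the aryl carbon in compounds 18–22 alike, so the descriptor stays R from step 8 to the target, and the (R)-catalyst is chosen because its shielding model leads to 3R.

Step 1
Reactants: 1 1,2,4-trimethoxybenzene; 2 prenyl bromide (1-bromo-3-methylbut-2-ene)
Product: 4 1,2,4-trimethoxy-3-prenylbenzene, via aryllithium 3 (not isolated)
Conditions: n-BuLi (1.1 equiv), THF, 0 °C → rt, 2 h; then 2 (1.2 equiv), −78 °C → rt
Reagents that add atoms: none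
Why: Directed ortho-metalation followed by SN2 allylation: C3–H, flanked by two methoxy groups, is the most acidic ring position of 1, and the hindered aryllithium attacks the primary carbon of the allylic bromide.

Step 2
Reactants: 4 1,2,4-trimethoxy-3-prenylbenzene
Product: 6 2,4,5-trimethoxy-3-prenylbenzaldehyde, via iminium chloride 5 (not isolated)
Conditions: POCl3 (1.5 equiv), DMF, 0 °C → 45 °C; then aq. NaOAc, rt
Reagents that add atoms: N,N-dimethylformamide, CN(C)C=O; water, O
Why: Vilsmeier–Haack formylation: the chloroiminium ion attacks C5, the only free position para to a methoxy group (and ortho to a second one), under conditions mild enough for the trisubstituted alkene, and water hydrolyses the iminium salt to the aldehyde.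

Step 3
Reactants: 6 2,4,5-trimethoxy-3-prenylbenzaldehyde
Product: 8 (2,4,5-trimethoxy-3-prenylphenyl)acetaldehyde, via aryl oxirane 7 (not isolated)
Conditions: Me3S+ I− (1.2 equiv), n-BuLi (1.15 equiv), THF, −10 °C; 6, −10 °C → rt; then MgBr2·OEt2 (1.0 equiv), 0 °C → rt; product stored cold under argon
Reagents that add atoms: trimethylsulfonium iodide, C[S+](C)C.[I-]
Why: Corey–Chaykovsky epoxidation followed by Meinwald rearrangement: the sulfonium ylide converts the aldehyde into the terminal epoxide, which the magnesium salt opens at the donor-stabilised benzylic carbon so that a 1,2-hydride shift gives the homologous aldehyde without Brønsted acid near the prenyl group, and the stereocentre of the racemic epoxide is lost in the shift.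

Step 4
Reactants: 9 3,5-dimethoxyphenol
Product: 10 (3,5-dimethoxyphenoxy)triisopropylsilane
Conditions: TIPSCl (1.1 equiv), imidazole (2.2 equiv), DMF, rt
Reagents that add atoms: chlorotriisopropylsilane, CC(C)[Si](Cl)(C(C)C)C(C)C
Why: Standard imidazole-assisted O-silylation; the bulky silyl ether removes the acidic proton and is too poor a directing group and too large to allow lithiation next to it.

Step 5
Reactants: 10 (3,5-dimethoxyphenoxy)triisopropylsilane; 2 prenyl bromide
Product: 13 3,5-dimethoxy-4-prenylphenol, via aryllithium 11 (not isolated), via silyl ether 12 (not isolated)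
Conditions: n-BuLi (1.05 equiv), THF, 0 °C → rt, 2 h; 2 (0.95 equiv), −78 °C → rt; then TBAF (1.3 equiv, 1 M in THF), rt; AcOH (1.3 equiv)
Reagents that add atoms: none
Why: Directed ortho-metalation at C4 between the two methoxy groups, SN2 allylation and fluoride desilylation in one flask; the bromide is kept limiting so that no alkylating agent is left when the phenoxide is unmasked.

Step 6
Reactants: 13 3,5-dimethoxy-4-prenylphenol
Product: 14 6-hydroxy-2,4-dimethoxy-3-prenylbenzaldehyde
Conditions: MgCl2 (2 equiv), Et3N (4 equiv), (CH2O)n (6 equiv), MeCN, reflux; then 1 M HCl, 0 °C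
Reagents that add atoms: paraformaldehyde (as formaldehyde), C=O
Why: Magnesium-mediated ortho-formylation (Casnati–Skattebøl): the magnesium phenoxide delivers formaldehyde to an ortho carbon only, a second formaldehyde oxidises the benzylic alkoxide by hydride transfer, and the two ortho positions of 13 are equivalent while the para position is blocked.

Step 7
Reactants: 14 6-hydroxy-2,4-dimethoxy-3-prenylbenzaldehyde
Product: 15 2-(hydroxymethyl)-3,5-dimethoxy-4-prenylphenol
Conditions: NaBH4 (1.0 equiv), THF/EtOH (4:1), 0 °C, 20 min; pH 7 buffer, extraction, cold concentration; no chromatography, used within the hour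
Reagents that add atoms: none
Why: Borohydride reduction of the aldehyde; the brief, cold reaction and neutral work-up are chosen because this doubly methoxy-activated salicyl alcohol loses water easily (over-reduction to the cresol, self-condensation), which is why it is made only when step 8 is ready.

Step 8
Reactants: 15 2-(hydroxymethyl)-3,5-dimethoxy-4-prenylphenol; 8 (2,4,5-trimethoxy-3-prenylphenyl)acetaldehyde
Product: 18 (3R)-5,7-dimethoxy-6-prenyl-3-(2,4,5-trimethoxy-3-prenylphenyl)chroman-2-ol (C2 anomer mixture), via o-quinone methide 16 (not isolated), via catalyst enamine 17 (not isolated)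
Conditions: 8 (1.5 equiv), (R)-α,α-diphenylprolinol trimethylsilyl ether (20 mol%), PhCO2H (20 mol%), CH2Cl2, 0 °C; 15 in CH2Cl2 added over 6 h, 0 °C → rt; rapid chromatography, carried on the same day
Reagents that add atoms: none
Why: The amine condenses with 8 to the E-enamine 17 while benzoic acid dehydrates 15 to the push–pull-stabilised o-quinone methide 16; the enamine β-carbon adds to the exocyclic CH2 of 16 (C3–C4, ring A re-aromatises) and the phenol then closes onto the iminium carbon, or onto the aldehyde after hydrolysis (O1–C2), water returning the catalyst. The closest known reaction type is the enamine-catalysed formal [4+2] (inverse-demand oxa-Diels–Alder) of in situ o-quinone methides with enolisable aldehydes, which gives 3-substituted chroman-2-ols. The dihydropyran ring closes by 6-exo-trig attack of the phenolic oxygen on the C=N+ (or C=O) carbon. C3 is controlled by the catalyst: the CPh2OSiMe3 group of the (R)-pyrrolidine shields the Si face of the s-trans E-enamine, the methide approaches the Re face, and this corresponds to 3R, while C2 is left as an anomer mixture that disappears in step 9. The step needs the methide to be taken by the enamine carbon and not by ring A of a second molecule of 15 or by the catalyst nitrogen, which the excess of 8, the slow dosing of 15 and the hindered amine should secure, and the 4,6-dimethoxy pattern lets the methide form with a weak acid that leaves both prenyl groups alone. Epimerisation should be slow because 18 is an α-branched aldehyde masked as a lactol, which the bulky catalyst does not readily convert back into an enamine.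

Step 9
Reactants: 18 (3R)-5,7-dimethoxy-6-prenyl-3-(2,4,5-trimethoxy-3-prenylphenyl)chroman-2-ol
Product: 19 (2R)-3-(6-hydroxy-2,4-dimethoxy-3-prenylphenyl)-2-(2,4,5-trimethoxy-3-prenylphenyl)propan-1-ol
Conditions: NaBH4 (2 equiv), MeOH/THF (1:1), 0 °C
Reagents that add atoms: none
Why: Borohydride reduction of the open hydroxy-aldehyde tautomer of the lactol removes the epimerisable aldehyde and the anomeric centre at once, and C3 is not touched.

Step 10
Reactants: 19 (2R)-3-(6-hydroxy-2,4-dimethoxy-3-prenylphenyl)-2-(2,4,5-trimethoxy-3-prenylphenyl)propan-1-ol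
Product: 20 (3R)-5,7-dimethoxy-6-prenyl-3-(2,4,5-trimethoxy-3-prenylphenyl)chromane
Conditions: PPh3 (1.5 equiv), DIAD (1.5 equiv), THF (0.02 M), 0 °C → rt
Reagents that add atoms: none
Why: Intramolecular Mitsunobu etherification: the phenol displaces the oxyphosphonium-activated primary alcohol in a 6-exo-tet closure, the usual way to close isoflavans, and the C3 stereocentre, one carbon away from the site of substitution, is untouched.

Step 11
Reactants: 20 (3R)-5,7-dimethoxy-6-prenyl-3-(2,4,5-trimethoxy-3-prenylphenyl)chromane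
Product: 21 2-[(3R)-5,7-dimethoxy-6-prenylchroman-3-yl]-5-methoxy-6-prenyl-1,4-benzoquinone
Conditions: CAN (2.3 equiv), MeCN/H2O (3:1), −10 °C → 0 °C, 15 min
Reagents that add atoms: water, O
Why: Oxidative demethylation of a para-dimethoxyarene with cerium(IV): the 1,2,4-trioxygenated ring B is oxidised at a lower potential than the 1,3,5-trioxygenated ring A, which has no para oxygen pair, water attacks C2′ and C5′ with loss of two methanol, and the short, cold reaction should spare the isolated alkenes.

Step 12
Reactants: 21 2-[(3R)-5,7-dimethoxy-6-prenylchroman-3-yl]-5-methoxy-6-prenyl-1,4-benzoquinone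
Product: 22 2-[(3R)-5,7-dimethoxy-6-prenylchroman-3-yl]-5-hydroxy-6-prenyl-1,4-benzoquinone (CNP0241224.1)
Conditions: 1 M aq. NaOH (3 equiv), THF/MeOH, 0 °C, argon; then cold 1 M HCl to pH 3
Reagents that add atoms: sodium hydroxide, [Na+].[OH-]
Why: Hydrolysis of a vinylogous ester by addition–elimination: hydroxide adds to C4′ and expels methoxide, the hydroxyquinone anion so formed is inert to further base, and the cold, brief, oxygen-free treatment with gentle acidification protects the benzylic C3–H and keeps the new OH from cyclising onto the neighbouring prenyl group.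

Compound list
1 | 1,2,4-trimethoxybenzene | COc1ccc(OC)c(OC)c1 | starting material
2 | prenyl bromide (1-bromo-3-methylbut-2-ene) | CC(C)=CCBr | starting material
3 | (2,3,6-trimethoxyphenyl)lithium | [Li]c1c(OC)ccc(OC)c1OC | intermediate
4 | 1,2,4-trimethoxy-3-prenylbenzene | COc1ccc(OC)c(CC=C(C)C)c1OC | intermediate
5 | N-methyl-N-[(2,4,5-trimethoxy-3-prenylphenyl)methylidene]methanaminium chloride | C[N+](C)=Cc1cc(OC)c(OC)c(CC=C(C)C)c1OC.[Cl-] | intermediate
6 | 2,4,5-trimethoxy-3-prenylbenzaldehyde | O=Cc1cc(OC)c(OC)c(CC=C(C)C)c1OC | intermediate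
7 | 2-(2,4,5-trimethoxy-3-prenylphenyl)oxirane (racemic) | COc1cc(C2CO2)c(OC)c(CC=C(C)C)c1OC | intermediate
8 | (2,4,5-trimethoxy-3-prenylphenyl)acetaldehyde | O=CCc1cc(OC)c(OC)c(CC=C(C)C)c1OC | intermediate
9 | 3,5-dimethoxyphenol | COc1cc(O)cc(OC)c1 | starting material
10 | (3,5-dimethoxyphenoxy)triisopropylsilane | COc1cc(OC)cc(O[Si](C(C)C)(C(C)C)C(C)C)c1 | intermediate
11 | {2,6-dimethoxy-4-[(triisopropylsilyl)oxy]phenyl}lithium | [Li]c1c(OC)cc(O[Si](C(C)C)(C(C)C)C(C)C)cc1OC | intermediate
12 | (3,5-dimethoxy-4-prenylphenoxy)triisopropylsilane | COc1cc(O[Si](C(C)C)(C(C)C)C(C)C)cc(OC)c1CC=C(C)C | intermediate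
13 | 3,5-dimethoxy-4-prenylphenol | COc1cc(O)cc(OC)c1CC=C(C)C | intermediate
14 | 6-hydroxy-2,4-dimethoxy-3-prenylbenzaldehyde | COc1cc(O)c(C=O)c(OC)c1CC=C(C)C | intermediate
15 | 2-(hydroxymethyl)-3,5-dimethoxy-4-prenylphenol | COc1cc(O)c(CO)c(OC)c1CC=C(C)C | intermediate
16 | 3,5-dimethoxy-6-methylidene-4-prenylcyclohexa-2,4-dien-1-one (o-quinone methide) | C=C1C(=O)C=C(OC)C(CC=C(C)C)=C1OC | intermediate
17 | (2R)-2-[diphenyl(trimethylsilyloxy)methyl]-1-[(E)-2-(2,4,5-trimethoxy-3-prenylphenyl)ethenyl]pyrrolidine | C[Si](C)(C)OC(c1ccccc1)(c1ccccc1)[C@H]1CCCN1/C=C/c1cc(OC)c(OC)c(CC=C(C)C)c1OC | intermediate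
18 | (3R)-5,7-dimethoxy-6-prenyl-3-(2,4,5-trimethoxy-3-prenylphenyl)chroman-2-ol (C2 anomer mixture) | COc1cc2c(c(OC)c1CC=C(C)C)C[C@H](c1cc(OC)c(OC)c(CC=C(C)C)c1OC)C(O)O2 | intermediate
19 | (2R)-3-(6-hydroxy-2,4-dimethoxy-3-prenylphenyl)-2-(2,4,5-trimethoxy-3-prenylphenyl)propan-1-ol | COc1cc(O)c(C[C@H](c2cc(OC)c(OC)c(CC=C(C)C)c2OC)CO)c(OC)c1CC=C(C)C | intermediate
20 | (3R)-5,7-dimethoxy-6-prenyl-3-(2,4,5-trimethoxy-3-prenylphenyl)chromane | COc1cc2c(c(OC)c1CC=C(C)C)C[C@H](c1cc(OC)c(OC)c(CC=C(C)C)c1OC)CO2 | intermediate
21 | 2-[(3R)-5,7-dimethoxy-6-prenylchroman-3-yl]-5-methoxy-6-prenyl-1,4-benzoquinone | COc1cc2c(c(OC)c1CC=C(C)C)C[C@H](C1=CC(=O)C(OC)=C(CC=C(C)C)C1=O)CO2 | intermediate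
22 | 2-[(3R)-5,7-dimethoxy-6-prenylchroman-3-yl]-5-hydroxy-6-prenyl-1,4-benzoquinone (CNP0241224.1) | COc1cc2c(c(OC)c1CC=C(C)C)C[C@H](C1=CC(=O)C(O)=C(CC=C(C)C)C1=O)CO2 | target

Total step count: 12
Longest linear sequence: 9 steps (steps 4–12, from 3,5-dimethoxyphenol 9 to 22); the ring-B branch (steps 1–3, then 8–12) has 8.

Steps most likely to fail

Step 8. The methide may be consumed by Friedel–Crafts self-condensation with ring A of a second molecule of 15, or by N-alkylation of the catalyst, before the enamine captures it. The enamine may also be attacked with poor facial selectivity, or the lactol may epimerise through its open aldehyde form. The fallback sets C3 by auxiliary-controlled enolate alkylation and uses no quinone methide.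
- Ring B: setting out from 8, Pinnick oxidation (NaClO2, NaH2PO4, large excess of 2-methyl-2-butene, t-BuOH/H2O) would give (2,4,5-trimethoxy-3-prenylphenyl)acetic acid F1. Pivaloyl chloride/Et3N (THF, −20 °C) would convert it into the mixed pivalic anhydride F2, which would acylate lithiated (R)-4-benzyloxazolidin-2-one to (4R)-4-benzyl-3-[(2,4,5-trimethoxy-3-prenylphenyl)acetyl]oxazolidin-2-one F3.
- Ring A: setting out from 14, TIPSOTf/2,6-lutidine would give 2,4-dimethoxy-3-prenyl-6-[(triisopropylsilyl)oxy]benzaldehyde F4. NaBH4 (EtOH, 0 °C) would give {2,4-dimethoxy-3-prenyl-6-[(triisopropylsilyl)oxy]phenyl}methanol F5. MsCl/Et3N (CH2Cl2, −20 °C), which delivers the chloride directly with so electron-rich a benzylic alcohol, would give [2-(chloromethyl)-3,5-dimethoxy-4-prenylphenoxy]triisopropylsilane F6, used at once in solution.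
- Coupling: the sodium enolate of F3 (NaHMDS, THF, −78 °C) would be alkylated by F6 on the face away from the benzyl group to give (4R)-4-benzyl-3-[(2R)-3-{2,4-dimethoxy-3-prenyl-6-[(triisopropylsilyl)oxy]phenyl}-2-(2,4,5-trimethoxy-3-prenylphenyl)propanoyl]oxazolidin-2-one F7.
- Return: LiBH4 (THF/H2O, 0 °C) would remove the auxiliary reductively to give (2R)-3-{2,4-dimethoxy-3-prenyl-6-[(triisopropylsilyl)oxy]phenyl}-2-(2,4,5-trimethoxy-3-prenylphenyl)propan-1-ol F8, and TBAF would free the phenol, which returns the route to diol 19.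

Step 11. Over-oxidation may occur: electron transfer from ring A, attack on the prenyl double bonds, or demethylation towards the ortho-quinone. The fallback replaces the chemical oxidant by electrolysis. Setting out from 20, constant-potential anodic oxidation in methanolic KOH (carbon anode, 0 °C) would oxidise and methoxylate only the para-dimethoxy pair. This would give the quinone bis(dimethyl ketal) (3R)-5,7-dimethoxy-3-[3,3,4,6,6-pentamethoxy-5-prenylcyclohexa-1,4-dien-1-yl]-6-prenylchromane F9. Dilute aqueous HCl in acetone at 0 °C would hydrolyse both ketals to quinone 21, where the route resumes.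

Step 12. Hydroxide may add at the unsubstituted quinone carbon C6′, or base may remove the C3–H through a quinone-methide tautomer and erode the stereocentre. The fallback cleaves the O–CH3 bond instead of the ring C–O bond and uses no base. Setting out from 21, BCl3 (1.2 equiv, CH2Cl2, −78 °C) would bind the C5′ carbonyl and the neighbouring methoxy oxygen and cleave the methyl group by chloride attack (chelation-directed Lewis-acid demethylation). This would give the dichloroboryl ether of the hydroxyquinone, 2-[(3R)-5,7-dimethoxy-6-prenylchroman-3-yl]-5-(dichloroboryloxy)-6-prenyl-1,4-benzoquinone F10, which ice-water would hydrolyse directly to target 22.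

Further compounds
F1 | step 8 | (2,4,5-trimethoxy-3-prenylphenyl)acetic acid | OC(=O)Cc1cc(OC)c(OC)c(CC=C(C)C)c1OC
F2 | step 8 | 2,2-dimethylpropanoic (2,4,5-trimethoxy-3-prenylphenyl)acetic anhydride | CC(C)(C)C(=O)OC(=O)Cc1cc(OC)c(OC)c(CC=C(C)C)c1OC
F3 | step 8 | (4R)-4-benzyl-3-[(2,4,5-trimethoxy-3-prenylphenyl)acetyl]oxazolidin-2-one | O=C(Cc1cc(OC)c(OC)c(CC=C(C)C)c1OC)N1[C@H](Cc2ccccc2)COC1=O
F4 | step 8 | 2,4-dimethoxy-3-prenyl-6-[(triisopropylsilyl)oxy]benzaldehyde | COc1cc(O[Si](C(C)C)(C(C)C)C(C)C)c(C=O)c(OC)c1CC=C(C)C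
F5 | step 8 | {2,4-dimethoxy-3-prenyl-6-[(triisopropylsilyl)oxy]phenyl}methanol | COc1cc(O[Si](C(C)C)(C(C)C)C(C)C)c(CO)c(OC)c1CC=C(C)C
F6 | step 8 | [2-(chloromethyl)-3,5-dimethoxy-4-prenylphenoxy]triisopropylsilane | COc1cc(O[Si](C(C)C)(C(C)C)C(C)C)c(CCl)c(OC)c1CC=C(C)C
F7 | step 8 | (4R)-4-benzyl-3-[(2R)-3-{2,4-dimethoxy-3-prenyl-6-[(triisopropylsilyl)oxy]phenyl}-2-(2,4,5-trimethoxy-3-prenylphenyl)propanoyl]oxazolidin-2-one | COc1cc(O[Si](C(C)C)(C(C)C)C(C)C)c(C[C@H](c2cc(OC)c(OC)c(CC=C(C)C)c2OC)C(=O)N2[C@H](Cc3ccccc3)COC2=O)c(OC)c1CC=C(C)C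
F8 | step 8 | (2R)-3-{2,4-dimethoxy-3-prenyl-6-[(triisopropylsilyl)oxy]phenyl}-2-(2,4,5-trimethoxy-3-prenylphenyl)propan-1-ol | COc1cc(O[Si](C(C)C)(C(C)C)C(C)C)c(C[C@H](c2cc(OC)c(OC)c(CC=C(C)C)c2OC)CO)c(OC)c1CC=C(C)C
F9 | step 11 | (3R)-5,7-dimethoxy-3-[3,3,4,6,6-pentamethoxy-5-prenylcyclohexa-1,4-dien-1-yl]-6-prenylchromane | COc1cc2c(c(OC)c1CC=C(C)C)C[C@H](C1=CC(OC)(OC)C(OC)=C(CC=C(C)C)C1(OC)OC)CO2
F10 | step 12 | 2-[(3R)-5,7-dimethoxy-6-prenylchroman-3-yl]-5-(dichloroboryloxy)-6-prenyl-1,4-benzoquinone | COc1cc2c(c(OC)c1CC=C(C)C)C[C@H](C1=CC(=O)C(OB(Cl)Cl)=C(CC=C(C)C)C1=O)CO2
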